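**Plan**
Numbering (germacrane): ring A is the carbocycle C1–C10, ring B is the lactone O–C6–C7–C11–C12, and C13 is the exocyclic CH2. The retrosynthesis cuts, in order, the ester C–O bond at O9, the ring A bond C7–C8, the C7=C11 bond of ring B, the O6–C12 ester bond, and C1=C10.
Enabling feature: the array O8–C8–C7–C11(=C13)–C12=O. C7 is the β-carbon of the ring B enoate, C8 is an α-oxy carbon next to the C9 carbinol, and C11=C13 lies where a radical addition–fragmentation leaves its double bond. A C8 radical closing on C7 of a 3-(sulfonylmethyl)butenolide therefore makes ring A, C7, C8 and the α-methylene lactone in one event.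
Forward order: side-chain epoxide ring (step 2); Wittig union of a tartrate ketone (C8–C10, C14) with a C1–C7 ylide (step 11); ring B by metathesis (step 15); ring A last (step 17); deprotection and O9 acylation.
Helpers: a carboxyl group on C8 (radical precursor, leaves as CO2), PhSO2 on C13 (radical leaving group), and the acetonide ring across O8/O9 (face control, removed in step 18).
Stereochemistry: C8/C9 come from (S,S)-tartrate and C6 from a catalytic enantioselective vinylation. C7 and the retention at C8 come from the two five-membered rings in the key step, and C2'/C3' from a Sharpless epoxidation. The E C4=C5 olefin comes from syn carboalumination and the Z C1=C10 olefin from the Wittig reaction.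

Key step: step 17

Remark on the chemistry: the CIP descriptors at C6, C7, C9 and C2' change along the route only because substituent priorities change. No centre is inverted.

**Step 1**
Reactants: 1 methyl angelate [methyl (Z)-2-methylbut-2-enoate]
Product: 2 (Z)-2-methylbut-2-en-1-ol
Conditions: i-Bu2AlH (2.2 equiv), CH2Cl2, −78 °C; aq. potassium sodium tartrate
Reagents that add atoms: none
Why: Hydride reduction of the ester to the allylic alcohol at low temperature should leave the trisubstituted Z olefin and its geometry untouched.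

**Step 2**
Reactants: 2 (Z)-2-methylbut-2-en-1-ol
Product: 3 [(2S,3R)-2,3-dimethyloxiran-2-yl]methanol
Conditions: Ti(OiPr)4 (10 mol%), (R,R)-diethyl tartrate (12 mol%), t-BuOOH, 4 Å molecular sieves, CH2Cl2, −20 °C
Reagents that add atoms: tert-butyl hydroperoxide, CC(C)(C)OO
Why: Sharpless asymmetric epoxidation, in which the (R,R)-tartrate titanium complex delivers oxygen to the face that gives 2S epoxy alcohols, and syn addition to the Z olefin fixes the trans relation of the two methyl groups, so both epoxide centres are set here.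

**Step 3**
Reactants: 3 [(2S,3R)-2,3-dimethyloxiran-2-yl]methanol
Product: 4 (2R,3R)-2,3-dimethyloxirane-2-carboxylic acid (epoxyangelic acid)
Conditions: TEMPO (10 mol%), PhI(OAc)2 (2.2 equiv), MeCN–H2O 1:1, 0 °C to rt
Reagents that add atoms: water, O
Why: Oxoammonium oxidation of the primary alcohol through the aldehyde hydrate to the acid is mild enough for the epoxide; C2 becomes R only through the priority change.

**Step 4**
Reactants: 5 dimethyl (4S,5S)-2,2-dimethyl-1,3-dioxolane-4,5-dicarboxylate
Product: 6 (4S,5S)-5-(methoxycarbonyl)-2,2-dimethyl-1,3-dioxolane-4-carboxylic acid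
Conditions: KOH (1.0 equiv), MeOH, 0 °C to rt; aq. HCl to pH 2
Reagents that add atoms: potassium hydroxide, [K+].[OH-]
Why: Mono-saponification of a C2-symmetric diester, in which the first carboxylate slows the second hydrolysis and both homotopic esters give the same product.

**Step 5**
Reactants: 6 (4S,5S)-5-(methoxycarbonyl)-2,2-dimethyl-1,3-dioxolane-4-carboxylic acid
Product: 8 methyl (4S,5S)-5-acetyl-2,2-dimethyl-1,3-dioxolane-4-carboxylate, via acid chloride 7 (not isolated)
Conditions: (COCl)2, DMF (cat.), CH2Cl2, 0 °C to rt, evaporate; MeMgBr (1.05 equiv), Fe(acac)3 (3 mol%), THF, −78 °C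
Reagents that add atoms: oxalyl chloride, O=C(Cl)C(=O)Cl (chlorine of 7 only); methylmagnesium bromide, C[Mg]Br
Why: Iron-catalysed acyl chloride–Grignard cross-coupling is faster at −78 °C than attack on the ester or on the new ketone, and the trans-dioxolane is the stable epimer, so C8 and C9 should be kept.

**Step 6**
Reactants: 9 5-chloropent-1-yne
Product: 12 (E)-6-chloro-3-methylhex-2-en-1-ol, via vinylalane 10 (not isolated), via lithium alanate 11 (not isolated)
Conditions: Me3Al (2 equiv), Cp2ZrCl2 (20 mol%), CH2Cl2, 0 °C to rt; evaporate, hexane, n-BuLi, −78 to 0 °C; (CH2O)n, THF, rt; aq. HCl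
Reagents that add atoms: trimethylaluminium, C[Al](C)C; n-butyllithium, [Li]CCCC (butyl and lithium of 11 only); formaldehyde (as paraformaldehyde), C=O
Why: Negishi zirconium-catalysed carboalumination adds Me and Al syn across the terminal alkyne, and hydroxymethylation of the alanate goes with retention, which sets the E C4=C5 olefin.

**Step 7**
Reactants: 12 (E)-6-chloro-3-methylhex-2-en-1-ol
Product: 13 (E)-6-chloro-3-methylhex-2-enal
Conditions: MnO2 (excess), CH2Cl2, rt
Reagents that add atoms: none
Why: Allylic alcohol oxidation with MnO2 is neutral and should not isomerise the E enal.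

**Step 8**
Reactants: 13 (E)-6-chloro-3-methylhex-2-enal
Product: 14 (3R,4E)-8-chloro-5-methylocta-1,4-dien-3-ol
Conditions: Zn(CH=CH2)2 (1.5 equiv, stock solution), (+)-MIB [(2R)-3-exo-morpholinoisoborneol, 5 mol%], toluene–hexane, −20 to 0 °C; aq. NH4Cl
Reagents that add atoms: divinylzinc, C=C[Zn]C=C
Why: Amino-alcohol-catalysed enantioselective 1,2-addition of an alkenylzinc to an enal, in which the (2R) ligand, the antipode of the one that delivers to the Si face, should deliver vinyl to the Re face and so set C6 (3R here).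

**Step 9**
Reactants: 14 (3R,4E)-8-chloro-5-methylocta-1,4-dien-3-ol
Product: 15 tert-butyl{[(3R,4E)-8-chloro-5-methylocta-1,4-dien-3-yl]oxy}dimethylsilane
Conditions: TBSCl, imidazole, DMF, rt
Reagents that add atoms: tert-butyldimethylsilyl chloride, CC(C)(C)[Si](C)(C)Cl
Why: Standard silylation protects the bis-allylic alcohol against the base and heat of the next two steps without touching C6.

**Step 10**
Reactants: 15 tert-butyl{[(3R,4E)-8-chloro-5-methylocta-1,4-dien-3-yl]oxy}dimethylsilane
Product: 17 [(4E,6R)-6-(tert-butyldimethylsilyloxy)-4-methylocta-4,7-dienyl]triphenylphosphonium iodide, via primary iodide 16 (not isolated)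
Conditions: NaI (3 equiv), PPh3 (1.5 equiv), MeCN, reflux
Reagents that add atoms: sodium iodide, [Na+].[I-]; triphenylphosphine, c1ccc(cc1)P(c1ccccc1)c1ccccc1
Why: Finkelstein exchange followed by SN2 quaternisation of PPh3 at the unhindered primary carbon C1.

**Step 11**
Reactants: 17 [(4E,6R)-6-(tert-butyldimethylsilyloxy)-4-methylocta-4,7-dienyl]triphenylphosphonium iodide; 8 methyl (4S,5S)-5-acetyl-2,2-dimethyl-1,3-dioxolane-4-carboxylate
Product: 19 methyl (4S,5R)-5-[(2Z,6E,8R)-8-(tert-butyldimethylsilyloxy)-6-methyldeca-2,6,9-trien-2-yl]-2,2-dimethyl-1,3-dioxolane-4-carboxylate, via phosphorus ylide 18 (not isolated)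
Conditions: KN(SiMe3)2, THF, −78 °C; then 8, −78 to 0 °C
Reagents that add atoms: none
Why: Wittig olefination with an unstabilised, lithium-free ylide, in which the kinetic oxaphosphetane of an α-alkoxy methyl ketone places the ylide chain beside the oxygenated carbon; this should give the Z C1=C10 olefin (C2 cis to C9), and the ketone reacts far faster than the ester.

**Step 12**
Reactants: 19 methyl (4S,5R)-5-[(2Z,6E,8R)-8-(tert-butyldimethylsilyloxy)-6-methyldeca-2,6,9-trien-2-yl]-2,2-dimethyl-1,3-dioxolane-4-carboxylate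
Product: 20 methyl (4S,5R)-5-[(2Z,6E,8R)-8-hydroxy-6-methyldeca-2,6,9-trien-2-yl]-2,2-dimethyl-1,3-dioxolane-4-carboxylate
Conditions: Bu4NF, AcOH (1:1), THF, 0 °C to rt
Reagents that add atoms: none
Why: Buffered fluoride desilylation spares the methyl ester, the acetonide and the acid-sensitive bis-allylic carbinol.

**Step 13**
Reactants: 21 2-(bromomethyl)acrylic acid
Product: 22 2-(phenylsulfonylmethyl)acrylic acid
Conditions: PhSO2Na (1.2 equiv), MeOH, reflux
Reagents that add atoms: sodium benzenesulfinate, [Na+].[O-]S(=O)c1ccccc1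
Why: S-alkylation of the sulfinate by the allylic bromide, where direct and allylic displacement give the same product.

**Step 14**
Reactants: 20 methyl (4S,5R)-5-[(2Z,6E,8R)-8-hydroxy-6-methyldeca-2,6,9-trien-2-yl]-2,2-dimethyl-1,3-dioxolane-4-carboxylate; 22 2-(phenylsulfonylmethyl)acrylic acid
Product: 23 the O6 2-(phenylsulfonylmethyl)acrylate of 20
Conditions: i-PrN=C=N-i-Pr, DMAP (10 mol%), CH2Cl2, 0 °C
Reagents that add atoms: none
Why: Steglich esterification acylates oxygen, so the C6–O bond and its configuration are kept.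

**Step 15**
Reactants: 23 the O6 2-(phenylsulfonylmethyl)acrylate of 20
Product: 24 methyl (4S,5R)-2,2-dimethyl-5-{(2Z,6E)-6-methyl-7-[(2S)-5-oxo-4-(phenylsulfonylmethyl)-2,5-dihydrofuran-2-yl]hepta-2,6-dien-2-yl}-1,3-dioxolane-4-carboxylate
Conditions: second-generation Grubbs catalyst RuCl2(=CHPh)(PCy3)(SIMes) (5 mol%), CH2Cl2 (5 mM), reflux
Reagents that add atoms: none
Why: Ring-closing metathesis, in which the catalyst loads on the only monosubstituted olefin (C7) and closes the five-membered ring B on the acrylate; the trisubstituted olefins are inert, and closure onto C1 would need an E olefin inside a seven-membered ring.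

**Step 16**
Reactants: 24 butenolide methyl ester
Product: 25 (4S,5R)-2,2-dimethyl-5-{(2Z,6E)-6-methyl-7-[(2S)-5-oxo-4-(phenylsulfonylmethyl)-2,5-dihydrofuran-2-yl]hepta-2,6-dien-2-yl}-1,3-dioxolane-4-carboxylic acid
Conditions: Me3SnOH (4 equiv), ClCH2CH2Cl, 60 °C; wash with dilute aq. HCl
Reagents that add atoms: trimethyltin hydroxide, C[Sn](C)(C)O
Why: Trimethyltin hydroxide hydrolysis is nearly neutral and favours the unhindered, α-alkoxy-activated methyl ester over the conjugated lactone of a secondary alcohol, so C6 and C8 should not epimerise.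

**Step 17**
Reactants: 25 butenolide carboxylic acid
Product: 29 (6S,7R,8R,9R)-8,9-(isopropylidenedioxy)germacra-1(10)Z,4E,11(13)-trien-12,6-olide (lactone and dioxolane both trans-fused to ring A), via potassium carboxylate 26 (not isolated), via C8 dioxolanyl radical 27 (not isolated), via C11 lactone radical 28 (not isolated)
Conditions: [Ir(dF(CF3)ppy)2(dtbbpy)]PF6 (2 mol%), K2HPO4 (1.2 equiv), degassed DMF (1 mM), blue LEDs (450 nm), 25 °C
Reagents that add atoms: dipotassium hydrogen phosphate, [K+].[K+].OP(=O)([O-])[O-] (potassium of 26 only)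
Why: Proposed new method: the photoexcited trivalent iridium complex oxidises carboxylate 26, loss of CO2 gives the nucleophilic dioxolanyl radical 27 at C8, this adds to C7 (the electrophilic β-carbon of the butenolide), the tertiary α-carbonyl radical 28 at C11 expels PhSO2• by β-scission and so unveils C11=C13, and divalent iridium reduces the sulfonyl radical to sulfinate, closing a redox-neutral cycle. The closest known reaction types are the intermolecular photoredox decarboxylative allylation of α-oxy acids with 2-(sulfonylmethyl)acrylates, decarboxylative Giese macrocyclisation of peptides and the anti-selective addition of carbon radicals to 5-substituted butenolides, and what is new is their union in a ten-membered carbocyclisation. Ring A closes in the 10-exo-trig mode (C8 bonds to C7, the spin moves to C11 outside the new ring), helped by three turn elements in the eight-atom tether, namely the Z C1=C10 olefin and the five-membered ring at each end. C7 is controlled by C6: bonding on the butenolide face opposite to C5 keeps the torsion C5–C6–C7–C8 staggered and gives the trans-fused lactone, whereas closure on the same face would have to eclipse it. C8 is controlled by C9: the nearly planar dioxolanyl radical bonds anti to the C10 substituent and returns the trans-dioxolane, that is net retention of the tartrate configuration and the threo 8,9-diol. The step needs cyclisation to outrun intermolecular coupling, hydrogen transfer and attack on the other olefins; high dilution and the absence of a hydrogen donor serve the first two, allylic 1,3-strain across the Z olefin keeps C9–H rather than C8 in the olefin plane and so away from the C2 hydrogens, polarity matching directs the nucleophilic radical to the only electron-poor olefin, and fast irreversible loss of the sulfonyl radical makes the addition productive.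

**Step 18**
Reactants: 29 macrocyclic acetonide
Product: 30 (6S,7S,8R,9R)-8,9-dihydroxygermacra-1(10)Z,4E,11(13)-trien-12,6-olide
Conditions: AcOH–H2O 4:1, 40 °C
Reagents that add atoms: none
Why: Acid-catalysed ketal hydrolysis with a weak acid, chosen so that neither the 1(10),4-diene is protonated (transannular cyclisation) nor the allylic C9–O bond ionised; no stereocentre is touched.

**Step 19**
Reactants: 30 (6S,7S,8R,9R)-8,9-dihydroxygermacra-1(10)Z,4E,11(13)-trien-12,6-olide; 4 (2R,3R)-2,3-dimethyloxirane-2-carboxylic acid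
Product: 32 target CNP0213766.4 [(6S,7S,8R,9R)-8-hydroxy-9-[(2R,3R)-2,3-epoxy-2-methylbutanoyloxy]germacra-1(10)Z,4E,11(13)-trien-12,6-olide], via mixed anhydride 31 (not isolated)
Conditions: 4 (1.0 equiv), 2,4,6-Cl3C6H2COCl, Et3N, toluene, rt; then 30, DMAP, toluene, −20 to 0 °C
Reagents that add atoms: 2,4,6-trichlorobenzoyl chloride, O=C(Cl)c1c(Cl)cc(Cl)cc1Cl (its acyl group stays in 31 only)
Why: Yamaguchi esterification, in which the α-quaternary acyl donor should prefer the allylic C9 hydroxyl (flanked by the flat sp2 carbon C10) over the C8 hydroxyl (wedged between the sp3 methines C7 and C9 beside the lactone), while one equivalent and low temperature limit double acylation.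

**Compound list**
1 | methyl angelate | C/C=C(/C)C(=O)OC | starting material
2 | (Z)-2-methylbut-2-en-1-ol | C/C=C(/C)CO | intermediate
3 | [(2S,3R)-2,3-dimethyloxiran-2-yl]methanol | OC[C@]1(C)O[C@@H]1C | intermediate
4 | (2R,3R)-2,3-dimethyloxirane-2-carboxylic acid | OC(=O)[C@]1(C)O[C@@H]1C | intermediate
5 | dimethyl (4S,5S)-2,2-dimethyl-1,3-dioxolane-4,5-dicarboxylate | COC(=O)[C@H]1OC(C)(C)O[C@@H]1C(=O)OC | starting material
6 | (4S,5S)-5-(methoxycarbonyl)-2,2-dimethyl-1,3-dioxolane-4-carboxylic acid | OC(=O)[C@H]1OC(C)(C)O[C@@H]1C(=O)OC | intermediate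
7 | methyl (4S,5S)-5-(chlorocarbonyl)-2,2-dimethyl-1,3-dioxolane-4-carboxylate | ClC(=O)[C@H]1OC(C)(C)O[C@@H]1C(=O)OC | intermediate
8 | methyl (4S,5S)-5-acetyl-2,2-dimethyl-1,3-dioxolane-4-carboxylate | CC(=O)[C@H]1OC(C)(C)O[C@@H]1C(=O)OC | intermediate
9 | 5-chloropent-1-yne | C#CCCCCl | starting material
10 | [(E)-5-chloro-2-methylpent-1-enyl]dimethylalane | C[Al](C)/C=C(\C)CCCCl | intermediate
11 | lithium butyl[(E)-5-chloro-2-methylpent-1-enyl]dimethylaluminate | CCCC[Al-](C)(C)/C=C(\C)CCCCl.[Li+] | intermediate
12 | (E)-6-chloro-3-methylhex-2-en-1-ol | OC/C=C(\C)CCCCl | intermediate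
13 | (E)-6-chloro-3-methylhex-2-enal | O=C/C=C(\C)CCCCl | intermediate
14 | (3R,4E)-8-chloro-5-methylocta-1,4-dien-3-ol | O[C@H](C=C)/C=C(\C)CCCCl | intermediate
15 | TBS ether of 14 | CC(C)(C)[Si](C)(C)O[C@H](C=C)/C=C(\C)CCCCl | intermediate
16 | tert-butyl{[(3R,4E)-8-iodo-5-methylocta-1,4-dien-3-yl]oxy}dimethylsilane | CC(C)(C)[Si](C)(C)O[C@H](C=C)/C=C(\C)CCCI | intermediate
17 | [(4E,6R)-6-(tert-butyldimethylsilyloxy)-4-methylocta-4,7-dienyl]triphenylphosphonium iodide | CC(C)(C)[Si](C)(C)O[C@H](C=C)/C=C(\C)CCC[P+](c1ccccc1)(c1ccccc1)c1ccccc1.[I-] | intermediate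
18 | ylide of 17 | CC(C)(C)[Si](C)(C)O[C@H](C=C)/C=C(\C)CCC=P(c1ccccc1)(c1ccccc1)c1ccccc1 | intermediate
19 | Wittig product, (4S,5R) dioxolane ester with (2Z,6E,8R) side chain, O6-TBS | CC(C)(C)[Si](C)(C)O[C@H](C=C)/C=C(\C)CC/C=C(/C)[C@H]1OC(C)(C)O[C@@H]1C(=O)OC | intermediate
20 | C6 alcohol from 19 | O[C@H](C=C)/C=C(\C)CC/C=C(/C)[C@H]1OC(C)(C)O[C@@H]1C(=O)OC | intermediate
21 | 2-(bromomethyl)acrylic acid | C=C(CBr)C(=O)O | starting material
22 | 2-(phenylsulfonylmethyl)acrylic acid | C=C(CS(=O)(=O)c1ccccc1)C(=O)O | intermediate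
23 | O6 2-(phenylsulfonylmethyl)acrylate of 20 | C=C(CS(=O)(=O)c1ccccc1)C(=O)O[C@H](C=C)/C=C(\C)CC/C=C(/C)[C@H]1OC(C)(C)O[C@@H]1C(=O)OC | intermediate
24 | (S)-3-(phenylsulfonylmethyl)butenolide methyl ester | O=C1O[C@@H](/C=C(\C)CC/C=C(/C)[C@H]2OC(C)(C)O[C@@H]2C(=O)OC)C=C1CS(=O)(=O)c1ccccc1 | intermediate
25 | butenolide carboxylic acid | O=C1O[C@@H](/C=C(\C)CC/C=C(/C)[C@H]2OC(C)(C)O[C@@H]2C(=O)O)C=C1CS(=O)(=O)c1ccccc1 | intermediate
26 | potassium salt of 25 | O=C1O[C@@H](/C=C(\C)CC/C=C(/C)[C@H]2OC(C)(C)O[C@@H]2C(=O)[O-])C=C1CS(=O)(=O)c1ccccc1.[K+] | intermediate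
27 | C8 dioxolan-4-yl radical | O=C1O[C@@H](/C=C(\C)CC/C=C(/C)[C@H]2OC(C)(C)O[CH]2)C=C1CS(=O)(=O)c1ccccc1 | intermediate
28 | cyclised C11 radical | O=C1O[C@H]2/C=C(\C)CC/C=C(/C)[C@H]3OC(C)(C)O[C@@H]3[C@@H]2[C]1CS(=O)(=O)c1ccccc1 | intermediate
29 | 8,9-O-isopropylidene macrocycle | C=C1C(=O)O[C@H]2/C=C(\C)CC/C=C(/C)[C@H]3OC(C)(C)O[C@@H]3[C@H]12 | intermediate
30 | 8,9-diol | C=C1C(=O)O[C@H]2/C=C(\C)CC/C=C(/C)[C@@H](O)[C@H](O)[C@H]12 | intermediate
31 | (2R,3R)-2,3-dimethyloxirane-2-carboxylic 2,4,6-trichlorobenzoic anhydride | O=C(OC(=O)[C@]1(C)O[C@@H]1C)c1c(Cl)cc(Cl)cc1Cl | intermediate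
32 | CNP0213766.4 | C=C1C(=O)O[C@H]2/C=C(\C)CC/C=C(/C)[C@@H](OC(=O)[C@]3(C)O[C@@H]3C)[C@H](O)[C@H]12 | target

**Counts**
Total steps: 19. Longest linear sequence: 13 steps from 9 (steps 6–12 and 14–19). The side branches are acid 4 (3 steps), ketone 8 (2 steps) and acid 22 (1 step).

**Steps most likely to fail**

1. Step 17 (bears the label "Proposed new method:"). The ten-membered closure may be slower than hydrogen transfer from the allylic C2/C3 positions to C8 or than intermolecular coupling. It may also bond on the wrong face of one of the five-membered rings.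

2. Step 19. Acylation may go to O8, the acyl group may migrate between O9 and O8, or both hydroxyls may react.
 - The fallback sets out from 30 and comes back at 32. It turns an unwanted preference for O8 into a temporary protection.
 - Et3SiCl/imidazole at −40 °C gives the 8-O-triethylsilyl ether F1.
 - Yamaguchi acylation of the remaining O9–H with excess 4 gives the silylated ester F2.
 - HF·pyridine in THF gives 32.

3. Step 16. The hydroxide source may open or add to the butenolide, C6 may lose its configuration through furanolate formation, or sulfinate may be eliminated on heating.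
 - The fallback sets out from 19 and comes back at 29. It cleaves the ester before the base-sensitive ring B exists.
 - LiOH on 19 gives the acid F3, and N-hydroxyphthalimide with N,N'-diisopropylcarbodiimide gives the redox-active ester F4.
 - HF·pyridine gives the alcohol F5, esterification with 22 gives the acrylate F6, and ring-closing metathesis gives the butenolide redox-active ester F7.
 - The C8 radical is then made reductively with Ru(bpy)3(PF6)2 (1 mol%) and Hantzsch ester in CH2Cl2 (1 mM) under blue light, without any base. It closes to 29 in the same way as in step 17.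

**Further compounds**
F1 | step 19 | 8-O-triethylsilyl ether of 30 | C=C1C(=O)O[C@H]2/C=C(\C)CC/C=C(/C)[C@@H](O)[C@H](O[Si](CC)(CC)CC)[C@H]12
F2 | step 19 | 8-O-triethylsilyl ether of 32 | C=C1C(=O)O[C@H]2/C=C(\C)CC/C=C(/C)[C@@H](OC(=O)[C@]3(C)O[C@@H]3C)[C@H](O[Si](CC)(CC)CC)[C@H]12
F3 | step 16 | carboxylic acid from 19 | CC(C)(C)[Si](C)(C)O[C@H](C=C)/C=C(\C)CC/C=C(/C)[C@H]1OC(C)(C)O[C@@H]1C(=O)O
F4 | step 16 | N-hydroxyphthalimide ester of F3 | CC(C)(C)[Si](C)(C)O[C@H](C=C)/C=C(\C)CC/C=C(/C)[C@H]1OC(C)(C)O[C@@H]1C(=O)ON1C(=O)c2ccccc2C1=O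
F5 | step 16 | C6 alcohol from F4 | O[C@H](C=C)/C=C(\C)CC/C=C(/C)[C@H]1OC(C)(C)O[C@@H]1C(=O)ON1C(=O)c2ccccc2C1=O
F6 | step 16 | O6 2-(phenylsulfonylmethyl)acrylate of F5 | C=C(CS(=O)(=O)c1ccccc1)C(=O)O[C@H](C=C)/C=C(\C)CC/C=C(/C)[C@H]1OC(C)(C)O[C@@H]1C(=O)ON1C(=O)c2ccccc2C1=O
F7 | step 16 | butenolide N-hydroxyphthalimide ester | O=C1O[C@@H](/C=C(\C)CC/C=C(/C)[C@H]2OC(C)(C)O[C@@H]2C(=O)ON2C(=O)c3ccccc3C2=O)C=C1CS(=O)(=O)c1ccccc1
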